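The rate constants belong to no real substance, and the outcome is calculated.

Look at the leftover at the end of each flask, a pool of target and isomer of the product, and ask how much of it is still target.

all flasks: substrate 0.72 M; partner 1.08 M; time 40 min
- eta: temperature 15 °C
- zeta: temperature 40 °C
- gamma: temperature 90 °C
- delta: temperature 65 °C

    substrate → intermediate (k1 = 0.0336 /min, Ea1 = 95.0 kJ/mol)
    partner + intermediate → target (k2 = 0.327 /M/min, Ea2 = 74.0 kJ/mol)
    2 partner → homo product (k3 = 0.384 /M/min, Ea3 = 70.0 kJ/mol)
    target ⇌ isomer of the product (K4 = 3.70, k4 = 0.0751 /min, Ea4 = 90.0 kJ/mol, ΔH4 = −22.0 kJ/mol)
    partner ⇌ dormant form (K5 = 2.17, k5 = 0.00628 /min, Ea5 = 95.0 kJ/mol, ΔH5 = −25.0 kJ/mol)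
    target → over-reaction product (k6 = 2.93 × 10⁻⁵ /min, Ea6 = 108 kJ/mol)
    (constants at 40 °C)

- for a step with 2 of a species take k times the square, and two of it per event
- at 40 °C the constants are as listed, elsewhere as the activation energies and enthalpies make them
- the share counts what is present at the end, not what went on to other products

* the best flask by share of target in all that became target or isomer of the product; "all alike" if 1.5 percentage points covers them all (eta / zeta / gamma / delta / all alike)
* share of target in all that became target or isomer of the product, eta
* share of target in all that became target or isomer of the product, zeta
* share of target in all that became target or isomer of the product, gamma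
* share of target in all that became target or isomer of the product, delta

Read K as isomer over target. The isomerisation then runs on one clock, the relaxation constant λ, forward plus back constant, 0.0954 /min in zeta. Take a batch of target born at one moment and left to this step: the excess of its share over the equilibrium share shrinks by the factor exp(−λ·age). So each flask needs an equilibrium share and a mean age.

Try the hot flasks first. In delta K falls to 1.98 and the relaxation half-life is 0.476 min, far shorter than 40 min, so take the equilibrium share, 33.5%. This is thermodynamic control. In gamma K is 1.16 and the clock is faster still, with half-life 0.0424 min, which gives 46.4%.

Now find the age. Freeze [substrate] at its charge, so [intermediate] climbs linearly with time. Partner thins by homo coupling as its charge over 1 plus time per first half-life, so the product [partner][intermediate], the birth rate of target, climbs from zero and goes flat only after that half-life. This curve holds until the step to target draws as much partner as homo coupling does, at a crossover time equal to the inverse root of the two constants times [substrate]. In eta that crossover is 188 min, later than the end, so use the curve for the whole run. Eta's partner half-life is 12.4 min, so the run is X = 3.22 half-lives long. Weighting by the curve puts the mean birth at (X^2/2 − X + ln(1+X))/(X − ln(1+X)) half-lives, which leaves a mean age of 16.2 min. With half-life 164 min and equilibrium share 11.5%, eta holds 94.1%. Zeta's equilibrium share is 21.3%, and the same age there gives 38.0%. Commit: eta is best.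

Reforge the weak link, zeta's age. Partner's first half-life by homo coupling there is 1.21 min, and crossover comes at 11.2 min, well inside the run. The partner remaining then lasts about one more crossover time at the flat rate, so births stop near twice that time. The mean age becomes 28.8 min and the share 26.3%. Young batches weigh more in an exponential, so I take this as a low estimate, and I expect zeta between 26.3% and 38.0%.

The forecast names eta, with 94.2%, 39% (range 36% to 43%), 46.4% and 33.6%, holding that in eta “it is too slow to get far from the freshly made target”. Its zeta stands above my bracket.

The simulation gives eta as best: 94.0% in eta, 30.5% in zeta, 46.4% in gamma, 33.6% in delta. The forecast's zeta is 8.5 percentage points high, and its number is what [partner] held at its starting value gives, whereas zeta's partner stood at 2.67% of its charge after 20.0 min. Put through λ, zeta's 30.5% reads as a mean age of 22.4 min, older than 16.2 min and younger than 28.8 min.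

Take eta's recipe at −10 °C. K is 18.4 and the clock slows to 1.11 × 10⁻⁴ /min. Partner's half-life there is 199 min, so X is 0.201, the same weighting gives a mean age of 13.7 min, and that age gives 99.9%. The computed share is 99.9%.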